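**Retrosynthetic overview**
1. Target 28 comes from the racemic tris-MOM isoflavanone 25: C3 is set by transfer-hydrogenative dynamic kinetic resolution, C4 is then reoxidised and the MOM ethers are removed.
2. Ring C is opened at O1–C2 (Mitsunobu closure of a primary alcohol onto an ortho phenol), which leads back to the open-chain aryl ketone 22.
3. The strategy rests on ring A (C4a, C5, C6, C7, C8, C8a): it carries oxygens on C5, C7 and C8a and the acyl carbon C4 on C4a, so it is an acylphloroglucinol, i.e. a folded tetraketide. Cutting C4a–C5 unfolds it to the 3,5,7-triketo ester 20.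
4. Ester 20 comes from diketo-dioxinone 18 (acylketene trapped by methanol); 18 comes from the dianion of keto-dioxinone 16 and the acid 13. Acid 13 is built from bromochromene 7, which comes from 4-bromoresorcinol and 2-methylbut-3-yn-2-ol.
5. Ring order: the pyran ring on ring B first (step 3), ring A second (step 11), ring C last (step 14).

Key step: step 11

Remark: Ar stands for 5-(methoxymethoxy)-2,2-dimethyl-2H-chromen-8-yl. Compounds 11–13 and 17–25 are racemic at the carbon that becomes C3; its configuration is fixed only in step 15. The target is (3S) by CIP analysis of the given SMILES.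

**Route**

Step 1
Reactants: 1 4-bromoresorcinol
Product: 2 2-bromo-5-(methoxymethoxy)phenol
Conditions: NaH (2.1 equiv.), THF/DMF, 0 °C; MOMCl (1.0 equiv.), −20 → 0 °C; NH4Cl
Reagents that add atoms: chloromethyl methyl ether (MOMCl), COCCl
Why: Williamson-type O-alkylation of the dianion, in which the phenoxide para to bromine is both the more basic and the less hindered one, so the single equivalent of MOMCl should go there.

Step 2
Reactants: 2 2-bromo-5-(methoxymethoxy)phenol; 3 2-methylbut-3-yn-2-ol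
Product: 5 1-bromo-4-(methoxymethoxy)-2-[(2-methylbut-3-yn-2-yl)oxy]benzene, via trifluoroacetate 4 (not isolated)
Conditions: 3, (CF3CO)2O, DBU, MeCN, −5 °C; then 2, DBU, CuCl2·2H2O (cat.), MeCN, 0 °C
Reagents that add atoms: none
Why: Copper-catalysed propargylic etherification of a phenol with a tertiary propargyl trifluoroacetate forms the hindered aryl 1,1-dimethylpropargyl ether under mild base without elimination to the enyne.

Step 3
Reactants: 5 1-bromo-4-(methoxymethoxy)-2-[(2-methylbut-3-yn-2-yl)oxy]benzene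
Product: 7 8-bromo-5-(methoxymethoxy)-2,2-dimethyl-2H-chromene, via allenylphenol 6 (not isolated)
Conditions: xylenes, 140 °C
Reagents that add atoms: none
Why: Aromatic propargyl Claisen rearrangement can only go to the free ortho carbon between the two oxygens (the other ortho carbon bears bromine), and the allenylphenol then closes to the chromene by 1,5-hydrogen shift and oxa-6π-electrocyclisation.

Step 4
Reactants: 7 8-bromo-5-(methoxymethoxy)-2,2-dimethyl-2H-chromene; 8 (2-ethoxy-2-oxoethyl)zinc bromide (BrZnCH2CO2Et, THF solution)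
Product: 9 ethyl 2-Ar-acetate
Conditions: Pd2(dba)3 (2 mol%), XPhos (8 mol%), THF, 60 °C
Reagents that add atoms: none
Why: Negishi-type cross-coupling of a Reformatsky reagent (oxidative addition of zerovalent palladium into the aryl bromide, transmetalation, reductive elimination) is a non-basic ester α-arylation that a bulky biarylphosphine carries through for ortho-alkoxy aryl bromides.

Step 5
Reactants: 9 ethyl 2-Ar-acetate; 10 paraformaldehyde
Product: 11 ethyl 3-hydroxy-2-Ar-propanoate (racemic)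
Conditions: (CH2O)n (1.1 equiv.), NaOEt (0.1 equiv.), DMSO, 20 °C; AcOH quench
Reagents that add atoms: none
Why: Base-catalysed aldol addition of the arylacetate enolate to formaldehyde (tropic-ester hydroxymethylation) gives the racemic β-hydroxy ester; near-stoichiometric formaldehyde and catalytic base at room temperature should limit double addition and dehydration.

Step 6
Reactants: 11 ethyl 3-hydroxy-2-Ar-propanoate (racemic)
Product: 12 ethyl 3-[tert-butyl(dimethyl)silyl]oxy-2-Ar-propanoate (racemic)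
Conditions: TBSCl, imidazole, DMF, 0 → 20 °C
Reagents that add atoms: tert-butyldimethylsilyl chloride (TBSCl), CC(C)(C)[Si](C)(C)Cl
Why: Standard imidazole-promoted silylation of a primary alcohol.

Step 7
Reactants: 12 ethyl 3-[tert-butyl(dimethyl)silyl]oxy-2-Ar-propanoate (racemic)
Product: 13 3-[tert-butyl(dimethyl)silyl]oxy-2-Ar-propanoic acid (racemic)
Conditions: LiOH·H2O, THF/H2O, 0 → 20 °C; then 0.5 M HCl, 0 °C, to pH 4
Reagents that add atoms: lithium hydroxide, [Li+].[OH-]
Why: Saponification by hydroxide addition to the ester carbonyl should outrun α-deprotonation in aqueous medium, so the β-silyloxy group is not eliminated and the primary silyl and aryl MOM ethers survive.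

Step 8
Reactants: 14 2,2,6-trimethyl-4H-1,3-dioxin-4-one; 15 acetyl chloride
Product: 16 2,2-dimethyl-6-(2-oxopropyl)-4H-1,3-dioxin-4-one
Conditions: LiN(SiMe3)2, THF, −78 °C; then 15 (0.5 equiv.), −78 → −20 °C; NH4Cl
Reagents that add atoms: none
Why: The vinylogous lithium enolate of the dioxinone is C-acylated at the methyl carbon by acetyl chloride (Claisen-type acylation), with the excess enolate taking up the more acidic product.

Step 9
Reactants: 13 3-[tert-butyl(dimethyl)silyl]oxy-2-Ar-propanoic acid (racemic); 16 2,2-dimethyl-6-(2-oxopropyl)-4H-1,3-dioxin-4-one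
Product: 18 6-{6-[tert-butyl(dimethyl)silyl]oxy-5-Ar-2,4-dioxohexyl}-2,2-dimethyl-4H-1,3-dioxin-4-one (racemic), via acyl imidazolide 17 (not isolated)
Conditions: 13, CDI, THF, 20 °C; separately 16 (3 equiv.), LiN(i-Pr)2 (6 equiv.), THF, −78 °C; combine at −78 → −40 °C; NH4Cl
Reagents that add atoms: none
Why: Claisen-type C-acylation at the terminal, most nucleophilic carbon of the keto-dioxinone dianion by an acyl imidazolide, with excess dianion absorbing the liberated imidazole and the acidic β-diketone product.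

Step 10
Reactants: 18 diketo-dioxinone (racemic)
Product: 20 methyl 9-[tert-butyl(dimethyl)silyl]oxy-8-Ar-3,5,7-trioxononanoate (racemic), via acylketene 19 (not isolated)
Conditions: MeOH (10 equiv.), toluene, 100 °C, sealed tube; concentrated and used crude
Reagents that add atoms: methanol, CO
Why: Thermal retro-hetero-Diels–Alder loss of acetone from the dioxinone gives an acylketene, and excess methanol should trap it faster than the internal enol oxygen can close a pyrone.

Step 11
Reactants: 20 methyl 9-[tert-butyl(dimethyl)silyl]oxy-8-Ar-3,5,7-trioxononanoate (racemic)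
Product: 22 3-[tert-butyl(dimethyl)silyl]oxy-2-Ar-1-(2,4,6-trihydroxyphenyl)propan-1-one (racemic), via acylcyclohexanetrione 21 (not isolated)
Conditions: Mg(OMe)2 (5 equiv.), MeOH, 20 → 60 °C; then 0.5 M HCl, 0 °C, to pH 5
Reagents that add atoms: none
Why: Excess Mg(OMe)2 converts the 3,5,7-trione into its magnesium-chelated bis-enolate (deprotonated at chain carbons 4 and 6), so the ketone carbonyls are masked as enolates and the ester carbon 1 is the only electrophile left; carbon 6 attacks it, methoxide leaves, and the 2-acylcyclohexane-1,3,5-trione 21 tautomerises to aromatic ring A (new bond C4a–C5 in isoflavanone numbering). The closest known reaction type is the magnesium- or alkoxide-mediated Claisen cyclisation of 3,5,7-triketo esters to acylphloroglucinols, the laboratory counterpart of chalcone-synthase folding. Ring A closes in a 6-(enolexo)-exo-trig acyl substitution. No stereocentre is formed and the benzylic carbon stays racemic. The step needs Claisen closure to win over aldol attack of carbon 2 on the carbon-7 ketone (resorcylate) and over O-acylation to a pyrone; the branched, aryl-bearing carbon 8 shields the carbon-7 carbonyl, its enolate form under excess base removes its electrophilicity, and magnesium chelation holds carbon 6 next to the ester while favouring C- over O-attack. Should some silanol be lost by β-elimination, the enone would still converge on ring C later by oxa-Michael closure.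

Step 12
Reactants: 22 3-[tert-butyl(dimethyl)silyl]oxy-2-Ar-1-(2,4,6-trihydroxyphenyl)propan-1-one (racemic)
Product: 23 3-[tert-butyl(dimethyl)silyl]oxy-1-[2-hydroxy-4,6-bis(methoxymethoxy)phenyl]-2-Ar-propan-1-one (racemic)
Conditions: MOMCl (2.2 equiv.), i-Pr2NEt, CH2Cl2, 0 → 20 °C
Reagents that add atoms: chloromethyl methyl ether (MOMCl), COCCl
Why: Amine-promoted O-alkylation protects the para and one ortho phenol, while the hydroxyl hydrogen-bonded to the ketone stays free, as in the usual bis-MOM protection of phloroacetophenones.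

Step 13
Reactants: 23 bis-MOM silyl ether (racemic)
Product: 24 3-hydroxy-1-[2-hydroxy-4,6-bis(methoxymethoxy)phenyl]-2-Ar-propan-1-one (racemic)
Conditions: HF·pyridine, pyridine, THF, 0 → 20 °C
Reagents that add atoms: none
Why: Fluoride-mediated cleavage of the primary silyl ether under buffered, weakly acidic conditions should leave the aryl MOM ethers and the β-hydroxy ketone untouched.

Step 14
Reactants: 24 3-hydroxy-1-[2-hydroxy-4,6-bis(methoxymethoxy)phenyl]-2-Ar-propan-1-one (racemic)
Product: 25 5,7-bis(methoxymethoxy)-3-Ar-2,3-dihydro-4H-chromen-4-one (racemic)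
Conditions: PPh3, DIAD, THF (0.02 M), 0 → 20 °C
Reagents that add atoms: none
Why: Intramolecular Mitsunobu etherification, in which the remaining ortho phenol displaces the activated primary alcohol in a 6-exo-tet closure of ring C (O1–C2); any dehydration to the α-methylene ketone converges on the same chromanone by oxa-Michael addition.

Step 15
Reactants: 25 5,7-bis(methoxymethoxy)-3-Ar-2,3-dihydro-4H-chromen-4-one (racemic)
Product: 26 (3S,4S)-5,7-bis(methoxymethoxy)-3-Ar-3,4-dihydro-2H-chromen-4-ol (cis)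
Conditions: RuCl(p-cymene)[(S,S)-TsDPEN] (3 mol%), HCO2H/Et3N (5:2), EtOAc, 40 °C
Reagents that add atoms: none
Why: Noyori-type asymmetric transfer hydrogenation with dynamic kinetic resolution: C3 epimerises through the enol in the amine/formate medium while the (S,S)-catalyst reduces the (3S)-ketone faster and delivers hydride to the carbonyl face that gives the (4S)-carbinol cis to the aryl group (the sense known for 4-chromanone), which fixes C3 as S.

Step 16
Reactants: 26 (3S,4S)-5,7-bis(methoxymethoxy)-3-Ar-3,4-dihydro-2H-chromen-4-ol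
Product: 27 (3S)-5,7-bis(methoxymethoxy)-3-Ar-2,3-dihydro-4H-chromen-4-one
Conditions: Dess–Martin periodinane, NaHCO3, CH2Cl2, 0 → 20 °C
Reagents that add atoms: none
Why: Dess–Martin oxidation of the benzylic alcohol under bicarbonate buffering is non-enolising, so the C4 ketone should return with the C3 (S) configuration intact.

Step 17
Reactants: 27 (3S)-5,7-bis(methoxymethoxy)-3-Ar-2,3-dihydro-4H-chromen-4-one
Product: 28 (3S)-5,7-dihydroxy-3-(5-hydroxy-2,2-dimethyl-2H-chromen-8-yl)-2,3-dihydro-4H-chromen-4-one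
Conditions: HCl (1.25 M in MeOH), 0 → 20 °C, stopped at full conversion; NaHCO3
Reagents that add atoms: none
Why: Acid-catalysed acetal exchange with methanol removes the three aryl MOM ethers; low temperature and short contact should keep acid-catalysed enolisation at C3 and addition to the chromene double bond slow.

**Compound list**
1 | 4-bromoresorcinol | Oc1ccc(Br)c(O)c1 | starting material
2 | 2-bromo-5-(methoxymethoxy)phenol | COCOc1ccc(Br)c(O)c1 | intermediate
3 | 2-methylbut-3-yn-2-ol | CC(C)(O)C#C | starting material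
4 | 2-methylbut-3-yn-2-yl trifluoroacetate (not isolated) | CC(C)(OC(=O)C(F)(F)F)C#C | intermediate
5 | 1-bromo-4-(methoxymethoxy)-2-[(2-methylbut-3-yn-2-yl)oxy]benzene | COCOc1ccc(Br)c(OC(C)(C)C#C)c1 | intermediate
6 | 6-bromo-3-(methoxymethoxy)-2-(3-methylbuta-1,2-dien-1-yl)phenol (not isolated) | COCOc1ccc(Br)c(O)c1C=C=C(C)C | intermediate
7 | 8-bromo-5-(methoxymethoxy)-2,2-dimethyl-2H-chromene | COCOc1ccc(Br)c2OC(C)(C)C=Cc12 | intermediate
8 | (2-ethoxy-2-oxoethyl)zinc bromide | CCOC(=O)C[Zn]Br | starting material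
9 | ethyl 2-[5-(methoxymethoxy)-2,2-dimethyl-2H-chromen-8-yl]acetate | CCOC(=O)Cc1ccc(OCOC)c2C=CC(C)(C)Oc12 | intermediate
10 | paraformaldehyde (formaldehyde) | C=O | starting material
11 | ethyl 3-hydroxy-2-[5-(methoxymethoxy)-2,2-dimethyl-2H-chromen-8-yl]propanoate, racemic | CCOC(=O)C(CO)c1ccc(OCOC)c2C=CC(C)(C)Oc12 | intermediate
12 | ethyl 3-[tert-butyl(dimethyl)silyl]oxy-2-[5-(methoxymethoxy)-2,2-dimethyl-2H-chromen-8-yl]propanoate, racemic | CCOC(=O)C(CO[Si](C)(C)C(C)(C)C)c1ccc(OCOC)c2C=CC(C)(C)Oc12 | intermediate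
13 | 3-[tert-butyl(dimethyl)silyl]oxy-2-[5-(methoxymethoxy)-2,2-dimethyl-2H-chromen-8-yl]propanoic acid, racemic | OC(=O)C(CO[Si](C)(C)C(C)(C)C)c1ccc(OCOC)c2C=CC(C)(C)Oc12 | intermediate
14 | 2,2,6-trimethyl-4H-1,3-dioxin-4-one | CC1=CC(=O)OC(C)(C)O1 | starting material
15 | acetyl chloride | CC(Cl)=O | starting material
16 | 2,2-dimethyl-6-(2-oxopropyl)-4H-1,3-dioxin-4-one | CC(=O)CC1=CC(=O)OC(C)(C)O1 | intermediate
17 | 3-[tert-butyl(dimethyl)silyl]oxy-1-(imidazol-1-yl)-2-[5-(methoxymethoxy)-2,2-dimethyl-2H-chromen-8-yl]propan-1-one, racemic (not isolated) | O=C(C(CO[Si](C)(C)C(C)(C)C)c1ccc(OCOC)c2C=CC(C)(C)Oc12)n1ccnc1 | intermediate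
18 | 6-{6-[tert-butyl(dimethyl)silyl]oxy-5-[5-(methoxymethoxy)-2,2-dimethyl-2H-chromen-8-yl]-2,4-dioxohexyl}-2,2-dimethyl-4H-1,3-dioxin-4-one, racemic | CC1(C)OC(CC(=O)CC(=O)C(CO[Si](C)(C)C(C)(C)C)c2ccc(OCOC)c3C=CC(C)(C)Oc23)=CC(=O)O1 | intermediate
19 | 9-[tert-butyl(dimethyl)silyl]oxy-8-[5-(methoxymethoxy)-2,2-dimethyl-2H-chromen-8-yl]non-1-ene-1,3,5,7-tetrone (acylketene, not isolated) | O=C=CC(=O)CC(=O)CC(=O)C(CO[Si](C)(C)C(C)(C)C)c1ccc(OCOC)c2C=CC(C)(C)Oc12 | intermediate
20 | methyl 9-[tert-butyl(dimethyl)silyl]oxy-8-[5-(methoxymethoxy)-2,2-dimethyl-2H-chromen-8-yl]-3,5,7-trioxononanoate, racemic | COC(=O)CC(=O)CC(=O)CC(=O)C(CO[Si](C)(C)C(C)(C)C)c1ccc(OCOC)c2C=CC(C)(C)Oc12 | intermediate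
21 | 2-{3-[tert-butyl(dimethyl)silyl]oxy-2-[5-(methoxymethoxy)-2,2-dimethyl-2H-chromen-8-yl]propanoyl}cyclohexane-1,3,5-trione (not isolated) | O=C1CC(=O)C(C(=O)C(CO[Si](C)(C)C(C)(C)C)c2ccc(OCOC)c3C=CC(C)(C)Oc23)C(=O)C1 | intermediate
22 | 3-[tert-butyl(dimethyl)silyl]oxy-2-[5-(methoxymethoxy)-2,2-dimethyl-2H-chromen-8-yl]-1-(2,4,6-trihydroxyphenyl)propan-1-one, racemic | CC(C)(C)[Si](C)(C)OCC(C(=O)c1c(O)cc(O)cc1O)c1ccc(OCOC)c2C=CC(C)(C)Oc12 | intermediate
23 | 3-[tert-butyl(dimethyl)silyl]oxy-1-[2-hydroxy-4,6-bis(methoxymethoxy)phenyl]-2-[5-(methoxymethoxy)-2,2-dimethyl-2H-chromen-8-yl]propan-1-one, racemic | CC(C)(C)[Si](C)(C)OCC(C(=O)c1c(O)cc(OCOC)cc1OCOC)c1ccc(OCOC)c2C=CC(C)(C)Oc12 | intermediate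
24 | 3-hydroxy-1-[2-hydroxy-4,6-bis(methoxymethoxy)phenyl]-2-[5-(methoxymethoxy)-2,2-dimethyl-2H-chromen-8-yl]propan-1-one, racemic | OCC(C(=O)c1c(O)cc(OCOC)cc1OCOC)c1ccc(OCOC)c2C=CC(C)(C)Oc12 | intermediate
25 | 5,7-bis(methoxymethoxy)-3-[5-(methoxymethoxy)-2,2-dimethyl-2H-chromen-8-yl]-2,3-dihydro-4H-chromen-4-one, racemic | CC1(C)C=Cc2c(OCOC)ccc(C3COc4cc(OCOC)cc(OCOC)c4C3=O)c2O1 | intermediate
26 | (3S,4S)-5,7-bis(methoxymethoxy)-3-[5-(methoxymethoxy)-2,2-dimethyl-2H-chromen-8-yl]-3,4-dihydro-2H-chromen-4-ol | CC1(C)C=Cc2c(OCOC)ccc([C@H]3COc4cc(OCOC)cc(OCOC)c4[C@H]3O)c2O1 | intermediate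
27 | (3S)-5,7-bis(methoxymethoxy)-3-[5-(methoxymethoxy)-2,2-dimethyl-2H-chromen-8-yl]-2,3-dihydro-4H-chromen-4-one | CC1(C)C=Cc2c(OCOC)ccc([C@H]3COc4cc(OCOC)cc(OCOC)c4C3=O)c2O1 | intermediate
28 | (3S)-5,7-dihydroxy-3-(5-hydroxy-2,2-dimethyl-2H-chromen-8-yl)-2,3-dihydro-4H-chromen-4-one | CC1(C)C=Cc2c(O)ccc([C@H]3COc4cc(O)cc(O)c4C3=O)c2O1 | target

**Step count**
Total: 17 steps. Longest linear sequence: 16 steps (steps 1–7, then 9–17); step 8 is the one-step side branch.

**Steps most likely to fail**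

1. Step 11. The chain may fold the wrong way: aldol attack of carbon 2 on the carbon-7 ketone would give a resorcylate, and O-acylation would give a pyrone; either could also start during the thermolysis of step 10. The fallback buys ring A as phloroglucinol instead of folding it. It sets out from ester 12 and returns at 23. Ester 12 is reduced with i-Bu2AlH (CH2Cl2, −78 °C) to 3-[tert-butyl(dimethyl)silyl]oxy-2-Ar-propanal F1. Phloroglucinol is converted with NaH and MOMCl into 1,3,5-tris(methoxymethoxy)benzene F2, which is lithiated between two MOM ethers (n-BuLi, THF, 0 °C, directed ortho-metalation) and added to the aldehyde to give the carbinol 3-[tert-butyl(dimethyl)silyl]oxy-2-Ar-1-[2,4,6-tris(methoxymethoxy)phenyl]propan-1-ol F3. Dess–Martin oxidation gives the ketone 3-[tert-butyl(dimethyl)silyl]oxy-2-Ar-1-[2,4,6-tris(methoxymethoxy)phenyl]propan-1-one F4. Chelation-assisted removal of one ortho MOM group with MgBr2·OEt2 (Et2O, 20 °C) then gives 23.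

2. Step 9. The strongly basic dianion may deprotonate the α-aryl acyl imidazolide instead of adding to it, leading to ketene formation or loss of silanolate. The fallback replaces the dianion by a soft-enolisation acylation. It sets out from acid 13 and dioxinone 14 and returns at 18. Acid 13 is converted with 1-chloro-N,N,2-trimethylpropenylamine (CH2Cl2, 0 °C) into the acid chloride 3-[tert-butyl(dimethyl)silyl]oxy-2-Ar-propanoyl chloride F5. The lithium enolate of 14 is acylated with the benzotriazolide of monoallyl malonate to give allyl 4-(2,2-dimethyl-4-oxo-4H-1,3-dioxin-6-yl)-3-oxobutanoate F6. MgCl2 and pyridine (CH2Cl2, 0 °C) C-acylate F6 with F5 at the carbon between ketone and ester, giving the allyl 2-acyl-3-oxobutanoate F7. Pd(PPh3)4 and morpholine (THF, 20 °C) then remove the allyl ester with decarboxylation to give 18.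

3. Step 17. Acid-catalysed enolisation at C3 may erode the enantiomeric purity, and acid may add across the chromene double bond. The fallback moves the acid step before the stereocentre is set and finishes with a fluoride deprotection. It sets out from 25 and returns at 28. Racemic 25 is deprotected with HCl in MeOH (40 °C) to the racemic triphenol 5,7-dihydroxy-3-(5-hydroxy-2,2-dimethyl-2H-chromen-8-yl)-2,3-dihydro-4H-chromen-4-one F8. Silylation with TBSCl, imidazole and DMAP (DMF, 50 °C) gives the racemic tris(tert-butyldimethylsilyl) ether F9. The conditions of step 15 give the (3S,4S)-tris-silyl chroman-4-ol F10, and the conditions of step 16 give the (3S)-tris-silyl chromanone F11. HF·pyridine (THF/pyridine, 0 °C) then frees 28 without acid or base strong enough to enolise C3.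

**Further compounds**
F1 | step 11 | 3-[tert-butyl(dimethyl)silyl]oxy-2-[5-(methoxymethoxy)-2,2-dimethyl-2H-chromen-8-yl]propanal, racemic | O=CC(CO[Si](C)(C)C(C)(C)C)c1ccc(OCOC)c2C=CC(C)(C)Oc12
F2 | step 11 | 1,3,5-tris(methoxymethoxy)benzene | COCOc1cc(OCOC)cc(OCOC)c1
F3 | step 11 | 3-[tert-butyl(dimethyl)silyl]oxy-2-[5-(methoxymethoxy)-2,2-dimethyl-2H-chromen-8-yl]-1-[2,4,6-tris(methoxymethoxy)phenyl]propan-1-ol, mixture of diastereomers | OC(c1c(OCOC)cc(OCOC)cc1OCOC)C(CO[Si](C)(C)C(C)(C)C)c1ccc(OCOC)c2C=CC(C)(C)Oc12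
F4 | step 11 | 3-[tert-butyl(dimethyl)silyl]oxy-2-[5-(methoxymethoxy)-2,2-dimethyl-2H-chromen-8-yl]-1-[2,4,6-tris(methoxymethoxy)phenyl]propan-1-one, racemic | O=C(c1c(OCOC)cc(OCOC)cc1OCOC)C(CO[Si](C)(C)C(C)(C)C)c1ccc(OCOC)c2C=CC(C)(C)Oc12
F5 | step 9 | 3-[tert-butyl(dimethyl)silyl]oxy-2-[5-(methoxymethoxy)-2,2-dimethyl-2H-chromen-8-yl]propanoyl chloride, racemic | ClC(=O)C(CO[Si](C)(C)C(C)(C)C)c1ccc(OCOC)c2C=CC(C)(C)Oc12
F6 | step 9 | allyl 4-(2,2-dimethyl-4-oxo-4H-1,3-dioxin-6-yl)-3-oxobutanoate | C=CCOC(=O)CC(=O)CC1=CC(=O)OC(C)(C)O1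
F7 | step 9 | allyl 2-{3-[tert-butyl(dimethyl)silyl]oxy-2-[5-(methoxymethoxy)-2,2-dimethyl-2H-chromen-8-yl]propanoyl}-4-(2,2-dimethyl-4-oxo-4H-1,3-dioxin-6-yl)-3-oxobutanoate | C=CCOC(=O)C(C(=O)CC1=CC(=O)OC(C)(C)O1)C(=O)C(CO[Si](C)(C)C(C)(C)C)c1ccc(OCOC)c2C=CC(C)(C)Oc12
F8 | step 17 | 5,7-dihydroxy-3-(5-hydroxy-2,2-dimethyl-2H-chromen-8-yl)-2,3-dihydro-4H-chromen-4-one, racemic | CC1(C)C=Cc2c(O)ccc(C3COc4cc(O)cc(O)c4C3=O)c2O1
F9 | step 17 | 5,7-bis[tert-butyl(dimethyl)silyl]oxy-3-{5-[tert-butyl(dimethyl)silyl]oxy-2,2-dimethyl-2H-chromen-8-yl}-2,3-dihydro-4H-chromen-4-one, racemic | CC1(C)C=Cc2c(O[Si](C)(C)C(C)(C)C)ccc(C3COc4cc(O[Si](C)(C)C(C)(C)C)cc(O[Si](C)(C)C(C)(C)C)c4C3=O)c2O1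
F10 | step 17 | (3S,4S)-5,7-bis[tert-butyl(dimethyl)silyl]oxy-3-{5-[tert-butyl(dimethyl)silyl]oxy-2,2-dimethyl-2H-chromen-8-yl}-3,4-dihydro-2H-chromen-4-ol | CC1(C)C=Cc2c(O[Si](C)(C)C(C)(C)C)ccc([C@H]3COc4cc(O[Si](C)(C)C(C)(C)C)cc(O[Si](C)(C)C(C)(C)C)c4[C@H]3O)c2O1
F11 | step 17 | (3S)-5,7-bis[tert-butyl(dimethyl)silyl]oxy-3-{5-[tert-butyl(dimethyl)silyl]oxy-2,2-dimethyl-2H-chromen-8-yl}-2,3-dihydro-4H-chromen-4-one | CC1(C)C=Cc2c(O[Si](C)(C)C(C)(C)C)ccc([C@H]3COc4cc(O[Si](C)(C)C(C)(C)C)cc(O[Si](C)(C)C(C)(C)C)c4C3=O)c2O1
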